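Gamma's charge is 1.55 times delta's, and at 8.00 h gamma's monomer in chains, as a fraction of its own charge, reads 1.53 times delta's.

all flasks: initiator 2.2 mM

|  | free monomer | remark | time |
|---|---|---|---|
| delta | 0.084 M (fed, over 15 h) | run made earlier |  |
| gamma | 0.13 M (fed, over 15 h) | run made earlier |  |
| noon | 0.15 M | everything together at the start | 5.0 h |
| autumn | 0.11 M (fed, over 15 h) |  | 15 h |

| run | time / h | monomer in chains / % | free monomer / % |
|---|---|---|---|
| delta | 1.33 | 0 | 9.3 |
| delta | 2.50 | 0 | 16.8 |
| delta | 4.00 | 0.3 | 24.6 |
| delta | 8.00 | 6.2 | 47.7 |
| delta | 15.0 | 44.7 | 52.2 |
| gamma | 1.33 | 0.5 | 7.5 |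
| gamma | 2.50 | 0 | 17.2 |
| gamma | 4.00 | 0 | 25.2 |
| gamma | 8.00 | 9.5 | 43.4 |
| gamma | 15.0 | 55.0 | 39.1 |

(standard deviation of a reading: 1 percentage point)

- percentages count the whole charge, also what has not yet gone in

1. the flask that ends with the higher amount of monomer in chains, in percent of the free monomer charged, or "neither" when 2 percentage points or less lies between them (noon / autumn / neither)
2. final monomer in chains, as a percentage of the free monomer charged, in noon
3. final monomer in chains, as a percentage of the free monomer charged, in autumn

The odd thing is that at 4.00 h gamma reads 25.2% free and 0% in chains, yet at 15.0 h it reads 55.0% in chains. Does free monomer wait for a clock? I suppose not. Suppose living ends form in proportion to free monomer and then capture it, a pseudo-first-order loss whose rate climbs with time. In a fed run free monomer then grows as time, ends as its square and chains as its fourth power, so delta's 6.2% at 8.00 h implies 0.388% at 4.00 h, which is inside the scatter.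

With everything in at the start, the same constant multiplies the fed figure by four times the square of dosing time over time. Scaling delta's reading so for noon gives 0.608. This capture count is the lifetimes of free monomer against capture up to that time, or the fraction of charge in chains if free monomer never ran down. My reckoning for noon is therefore 45.6%. Autumn, interpolated between delta and gamma, gives 50.5%.

The forecast says autumn, with 1% for noon and 50% for autumn, reading “a clock-like induction, probably set by the initiator”. Its noon differs from mine.

The flasks give autumn, with 45.1% for noon and 51.9% for autumn.

    free monomer + initiator → living end + monomer in chains (k = 0.0170 M⁻¹ min⁻¹)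
    free monomer + living end → monomer in chains + living end, rate k2*[living end]*[free monomer] (k = 3.70 M⁻¹ min⁻¹)
    monomer in chains + living end → free monomer + living end, rate k3*[living end] as long as [monomer in chains] is above zero (k = 0.0260 min⁻¹)
    initiator → spent initiator (k = 1.20 × 10⁻⁴ min⁻¹)
    free monomer + monomer in chains → side product (k = 0.00240 M⁻¹ min⁻¹)

The gradual adding of free monomer is the main reason autumn ends at 51.9%: the same flask with everything in at the start ends with 82.1%. Noon shows this from the other side, as one part of its difference from autumn: fed gradually it holds 2.03% in chains at 5.0 h and not 45.1%, with a fed count of 0.0169.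

In a neighbour of autumn, fed the same way with 0.044 M, the count at 15 h is 0.401, half of delta's, so I expect well under delta's 44.7%. It ends with 29.9% in chains and more free, 69.3%.

All runs are simulated with constants of no real substance.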